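**Plan**
- Retrosynthetic cuts, in order: the two tert-butyl esters and the C-20 thioester (functional-group level); C-13–C-16 (ring D); C-5–C-10 and C-6–C-8 together (rings A and B); C-9–C-10 (lactone-forming Michael addition); the C-8–O ester bond; C-1–C-10.
- Enabling feature: C-10 carries the formyl carbon C-20 (carbanion-stabilising), C-8 is γ to the C-12 ketone of ring C (terminus of a C-8/C-14/C-13 π-allyl), and C-6 carries the carboxyl C-7. C-10–C-9–C-8 is therefore a 1,3-dipole and C-5=C-6 an acrylate, so ring B is a (3+2) adduct and ring A is the tether.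
- Forward order: ring C is bought as a quinone monoketal; a temporary γ-lactone (C-8–O–CO–C-10) is closed by a desymmetrising Michael addition; palladium opens it with loss of CO2 and closes rings A and B in one operation; ring D is closed last by gold catalysis.
- Stereochemistry: C-4 from a cinchona-catalysed Michael addition; C-8/C-9 from an organocatalytic desymmetrisation; C-10, C-5, C-6 (and C-8, with retention) in the key step under matched control by C-9 and C-4; C-13 by the bridge.
- Helpers, removed later: the extra lactone carboxyl (lost as CO2), the S-ethyl thioester (latent C-20 aldehyde), tert-butyl esters (C-7, C-19), the dimethyl ketal (masks the dienone).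

Key step: step 12

Assumption: tert-butyl 2-cyanopropanoate (1) is taken as purchasable (otherwise one methylation of tert-butyl cyanoacetate); gibberellane numbering (C-1 to C-20) is used for all intermediates, and the target is treated as the open aldehyde diacid drawn in its SMILES.

Step 1
Reactants: 1 tert-butyl 2-cyanopropanoate; 2 acrolein
Product: 3 tert-butyl (2R)-2-cyano-2-methyl-5-oxopentanoate
Conditions: cupreidine-derived 6'-OH bifunctional catalyst (10 mol %, pseudo-enantiomer chosen for R), CH2Cl2, −25 °C
Reagents that add atoms: none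
Why: Cinchona-alkaloid-catalysed Michael addition of an α-substituted cyanoacetate to an enal, in which the catalyst should set the quaternary centre C-4.

Step 2
Reactants: 3 tert-butyl (2R)-2-cyano-2-methyl-5-oxopentanoate
Product: 4 tert-butyl (2R)-2-cyano-5,5-dimethoxy-2-methylpentanoate
Conditions: HC(OMe)3, MeOH, PPTS (cat.), 25 °C
Reagents that add atoms: trimethyl orthoformate COC(OC)OC; methanol CO
Why: Acid-catalysed acetalisation masks the enolisable C-1 aldehyde for the next two steps, and the tert-butyl ester and nitrile should be inert to PPTS.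

Step 3
Reactants: 4 tert-butyl (2R)-2-cyano-5,5-dimethoxy-2-methylpentanoate
Product: 6 tert-butyl (2R)-2-formyl-5,5-dimethoxy-2-methylpentanoate, via aluminium aldimine 5 (not isolated)
Conditions: i-Bu2AlH (1.2 equiv), toluene, −78 °C; aq. potassium sodium tartrate, pH 5
Reagents that add atoms: water O
Why: Nitrile-to-aldehyde reduction should stop at the aluminium aldimine at −78 °C, which the mildly acidic work-up hydrolyses while the hindered tert-butyl ester and the acetal survive.

Step 4
Reactants: 6 tert-butyl (2R)-2-formyl-5,5-dimethoxy-2-methylpentanoate; 7 tert-butyl (triphenyl-λ5-phosphanylidene)acetate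
Product: 8 di-tert-butyl (2E,4R)-4-(3,3-dimethoxypropyl)-4-methylpent-2-enedioate
Conditions: toluene, 90 °C
Reagents that add atoms: none
Why: Wittig olefination with a stabilised ylide should give the (E)-enoate (C-5=C-6) from the ester-activated neopentyl aldehyde, which has no α-hydrogen to lose.

Step 5
Reactants: 8 di-tert-butyl (2E,4R)-4-(3,3-dimethoxypropyl)-4-methylpent-2-enedioate
Product: 9 di-tert-butyl (2E,4R)-4-methyl-4-(3-oxopropyl)pent-2-enedioate
Conditions: AcOH–THF–H2O (3:1:1), 40 °C
Reagents that add atoms: water O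
Why: Mild aqueous acid hydrolyses the dimethyl acetal and should leave both tert-butyl esters untouched.

Step 6
Reactants: 9 di-tert-butyl (2E,4R)-4-methyl-4-(3-oxopropyl)pent-2-enedioate; 10 Meldrum's acid
Product: 12 di-tert-butyl (2E,4R)-4-[3-(2,2-dimethyl-4,6-dioxo-1,3-dioxan-5-yl)propyl]-4-methylpent-2-enedioate, via alkylidene Meldrum's acid 11 (not isolated)
Conditions: Hantzsch ester (1.1 equiv), L-proline (10 mol %), EtOH, 25 °C
Reagents that add atoms: none
Why: Three-component reductive alkylation (Knoevenagel condensation, then conjugate hydride transfer to the alkylidene Meldrum's acid) installs C-10 with both of its carbonyl carbons, and the unactivated enoate should not be reduced.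

Step 7
Reactants: 12 di-tert-butyl (2E,4R)-4-[3-(2,2-dimethyl-4,6-dioxo-1,3-dioxan-5-yl)propyl]-4-methylpent-2-enedioate
Product: 13 (6R,7E)-9-tert-butoxy-6-(tert-butoxycarbonyl)-2-[(ethylsulfanyl)carbonyl]-6-methyl-9-oxonon-7-enoic acid (C-2 epimers)
Conditions: EtSH (5 equiv), toluene, 80 °C, sealed tube
Reagents that add atoms: ethanethiol CCS
Why: Thiolysis of the Meldrum's acid ring (acyl substitution with loss of acetone) gives the malonic acid half thioester, the thioester being the latent C-20 aldehyde and the acid the future lactone carbonyl.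

Step 8
Reactants: 14 4,4-dimethoxycyclohexa-2,5-dien-1-one; 15 propargyl bromide
Product: 16 4,4-dimethoxy-1-(prop-2-yn-1-yl)cyclohexa-2,5-dien-1-ol
Conditions: Zn dust, THF, 0 °C; aq. NH4Cl
Reagents that add atoms: none
Why: Barbier propargylation, in which the allenylzinc reagent should add 1,2 to the dienone carbonyl with allylic transposition to give the homopropargylic tertiary alcohol that carries C-15 to C-17 on C-8.

Step 9
Reactants: 13 malonic acid half thioester; 16 4,4-dimethoxy-1-(prop-2-yn-1-yl)cyclohexa-2,5-dien-1-ol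
Product: 17 4,4-dimethoxy-1-(prop-2-yn-1-yl)cyclohexa-2,5-dien-1-yl ester of acid 13 (mixed malonate ester/thioester, C-10 epimers)
Conditions: DCC (1.2 equiv), CH2Cl2, 0 °C to 25 °C, no amine base
Reagents that add atoms: none
Why: Carbodiimide esterification of a tertiary alcohol with a malonic half ester (acylketene pathway) should work without base, and the ketal keeps ring C from being a Michael acceptor before the catalyst-controlled step.

Step 10
Reactants: 17 ketal mixed malonate
Product: 18 4-oxo-1-(prop-2-yn-1-yl)cyclohexa-2,5-dien-1-yl ester of acid 13 (dienone, C-10 epimers)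
Conditions: 10% aq. oxalic acid on SiO2, CH2Cl2, 25 °C
Reagents that add atoms: water O
Why: Mild acidic hydrolysis of the dimethyl ketal unveils the cross-conjugated dienone, and in the absence of base no background cyclisation should occur.

Step 11
Reactants: 18 dienone mixed malonate
Product: 19 S-ethyl (3aS,7aS)-3-[(4R,5E)-7-tert-butoxy-4-(tert-butoxycarbonyl)-4-methyl-7-oxohept-5-en-1-yl]-2,5-dioxo-7a-(prop-2-yn-1-yl)-2,3,3a,4,5,7a-hexahydro-1-benzofuran-3-carbothioate (cis-fused lactone; C-3 epimers)
Conditions: quinine-derived bifunctional squaramide (10 mol %, pseudo-enantiomer chosen for 3aS,7aS), toluene, 0 °C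
Reagents that add atoms: none
Why: Organocatalytic desymmetrising intramolecular Michael addition (5-exo-trig) of the malonate-type carbon C-10 to one of the two enone arms of the dienone forms C-9–C-10; the tether forces the cis-fused γ-lactone, the catalyst should select the arm and so set C-9 and C-8, and the hindered tert-butyl enoate is a far poorer acceptor than the dienone.

Step 12
Reactants: 19 cis-fused lactone thioester
Product: 22 tricyclic enone thioester, via palladium allyl thioester enolate 20 (not isolated), via palladium allyl ester enolate 21 (not isolated)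
Conditions: Pd2(dba)3·CHCl3 (5 mol %), dppe (12 mol %), DMSO, 60 °C, 0.01 M
Reagents that add atoms: none
Why: Proposed new method: zerovalent palladium ionises the allylic lactone C-8–O bond anti to oxygen, the β-thioester carboxylate loses CO2, and the zwitterion (thioester enolate at C-10, π-allyl over C-8/C-14/C-13) adds as a 1,3-dipole to the tethered acrylate, the enolate closing ring A by 6-exo-trig Michael addition to C-5 and the new ester enolate at C-6 closing ring B by 5-exo attack on the allyl terminus C-8; the closest known reaction type is the palladium-catalysed (3+2) cycloaddition of allyl/carbanion zwitterions from vinylcyclopropanes or vinyl lactones with acrylates, here made intramolecular and decarboxylative. C-10 should be set by C-9 (H-9 eclipses the enolate by allylic 1,3-strain and C-5 enters anti to the bulky allyl carbon C-8) and by a chair transition state with ring C on C-10 and C-6 on C-5 equatorial and the C-4 ester axial (smaller than methyl) as fixed by (R)-C-4, so the two controlling elements are matched and C-5 gets its β hydrogen (trans A/B). C-6 should take its ester on the face away from C-4, and C-8 is formed with net retention (double inversion) because the tether holds the nucleophile on the face the lactone oxygen left, giving the cis B/C fusion with the propargyl group β. The step needs Michael addition before unproductive collapse (cyclopropane and O-alkylation products can re-ionise, and without external base the C-12 ketone is not enolised) and attack at C-8 instead of C-13 (five- against seven-membered ring, and the terminus remote from the ketone).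

Step 13
Reactants: 22 tricyclic enone thioester
Product: 23 dimethylphenylsilyl enol ether (C-12(OSi)=C-13, C-14 now CH2; otherwise as 22)
Conditions: [(Ph3P)CuH]6 (5 mol %), PhMe2SiH (1.5 equiv), toluene, 0 °C to 25 °C
Reagents that add atoms: dimethylphenylsilane C[SiH](C)c1ccccc1
Why: Copper-hydride-catalysed 1,4-hydrosilylation of the enone should give the silyl enol ether regiospecifically at C-12/C-13, which is what tells C-13 from C-11.

Step 14
Reactants: 23 dimethylphenylsilyl enol ether
Product: 24 tetracyclic thioester (ring D closed, C-16=C-17 exocyclic methylene, C-12 ketone; C-20 S-ethyl thioester, C-7 and C-19 tert-butyl esters)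
Conditions: Ph3PAuCl (5 mol %), AgBF4 (5 mol %), CH2Cl2–MeOH (10:1), 25 °C
Reagents that add atoms: none
Why: Carbocyclisation of the silyl enol ether onto the terminal alkyne catalysed by monovalent gold (5-exo-dig, Conia-ene type) forms C-13–C-16 and the exocyclic methylene, and the bridge can only form on the face of the C-8 propargyl group, which fixes C-13.

Step 15
Reactants: 24 tetracyclic thioester
Product: 25 di-tert-butyl ester of the target (C-20 aldehyde)
Conditions: Et3SiH (3 equiv), 10% Pd/C (5 mol %), acetone, 25 °C
Reagents that add atoms: none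
Why: Fukuyama reduction should convert the thioester chemoselectively into the aldehyde, the ketone and tert-butyl esters being inert and the hindered 1,1-disubstituted alkene expected to survive.

Step 16
Reactants: 25 di-tert-butyl ester of the target
Product: 26 target CNP0412196.1
Conditions: CF3CO2H–CH2Cl2 (1:4), 0 °C to 25 °C
Reagents that add atoms: none
Why: Acidolysis of both tert-butyl esters (loss of isobutene) releases the C-7 and C-19 acids without base, so the epimerisable C-6 should stay intact.

**Compound list**
1 | tert-butyl 2-cyanopropanoate (racemic) | CC(C#N)C(=O)OC(C)(C)C | starting material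
2 | acrolein | C=CC=O | starting material
3 | tert-butyl (2R)-2-cyano-2-methyl-5-oxopentanoate | O=CCC[C@@](C)(C(=O)OC(C)(C)C)C#N | intermediate
4 | tert-butyl (2R)-2-cyano-5,5-dimethoxy-2-methylpentanoate | COC(OC)CC[C@@](C)(C(=O)OC(C)(C)C)C#N | intermediate
5 | tert-butyl (2R)-2-[(diisobutylalumanyl)iminomethyl]-5,5-dimethoxy-2-methylpentanoate (not isolated) | COC(OC)CC[C@@](C)(C(=O)OC(C)(C)C)C=N[Al](CC(C)C)CC(C)C | intermediate
6 | tert-butyl (2R)-2-formyl-5,5-dimethoxy-2-methylpentanoate | COC(OC)CC[C@@](C)(C(=O)OC(C)(C)C)C=O | intermediate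
7 | tert-butyl (triphenyl-λ5-phosphanylidene)acetate | CC(C)(C)OC(=O)C=P(c1ccccc1)(c1ccccc1)c1ccccc1 | starting material
8 | di-tert-butyl (2E,4R)-4-(3,3-dimethoxypropyl)-4-methylpent-2-enedioate | COC(OC)CC[C@@](C)(C(=O)OC(C)(C)C)/C=C/C(=O)OC(C)(C)C | intermediate
9 | di-tert-butyl (2E,4R)-4-methyl-4-(3-oxopropyl)pent-2-enedioate | O=CCC[C@@](C)(C(=O)OC(C)(C)C)/C=C/C(=O)OC(C)(C)C | intermediate
10 | Meldrum's acid (2,2-dimethyl-1,3-dioxane-4,6-dione) | CC1(C)OC(=O)CC(=O)O1 | starting material
11 | di-tert-butyl (2E,4R)-4-[3-(2,2-dimethyl-4,6-dioxo-1,3-dioxan-5-ylidene)propyl]-4-methylpent-2-enedioate (not isolated) | CC1(C)OC(=O)C(=CCC[C@@](C)(C(=O)OC(C)(C)C)/C=C/C(=O)OC(C)(C)C)C(=O)O1 | intermediate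
12 | di-tert-butyl (2E,4R)-4-[3-(2,2-dimethyl-4,6-dioxo-1,3-dioxan-5-yl)propyl]-4-methylpent-2-enedioate | CC1(C)OC(=O)C(CCC[C@@](C)(C(=O)OC(C)(C)C)/C=C/C(=O)OC(C)(C)C)C(=O)O1 | intermediate
13 | (6R,7E)-9-tert-butoxy-6-(tert-butoxycarbonyl)-2-[(ethylsulfanyl)carbonyl]-6-methyl-9-oxonon-7-enoic acid (C-2 epimers) | OC(=O)C(CCC[C@@](C)(C(=O)OC(C)(C)C)/C=C/C(=O)OC(C)(C)C)C(=O)SCC | intermediate
14 | 4,4-dimethoxycyclohexa-2,5-dien-1-one | COC1(OC)C=CC(=O)C=C1 | starting material
15 | propargyl bromide (3-bromoprop-1-yne) | C#CCBr | starting material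
16 | 4,4-dimethoxy-1-(prop-2-yn-1-yl)cyclohexa-2,5-dien-1-ol | C#CCC1(O)C=CC(OC)(OC)C=C1 | intermediate
17 | 4,4-dimethoxy-1-(prop-2-yn-1-yl)cyclohexa-2,5-dien-1-yl ester of 13 (C-10 epimers) | C#CCC1(OC(=O)C(CCC[C@@](C)(C(=O)OC(C)(C)C)/C=C/C(=O)OC(C)(C)C)C(=O)SCC)C=CC(OC)(OC)C=C1 | intermediate
18 | 4-oxo-1-(prop-2-yn-1-yl)cyclohexa-2,5-dien-1-yl ester of 13 (C-10 epimers) | C#CCC1(OC(=O)C(CCC[C@@](C)(C(=O)OC(C)(C)C)/C=C/C(=O)OC(C)(C)C)C(=O)SCC)C=CC(=O)C=C1 | intermediate
19 | S-ethyl (3aS,7aS)-3-[(4R,5E)-7-tert-butoxy-4-(tert-butoxycarbonyl)-4-methyl-7-oxohept-5-en-1-yl]-2,5-dioxo-7a-(prop-2-yn-1-yl)-2,3,3a,4,5,7a-hexahydro-1-benzofuran-3-carbothioate (C-3 epimers) | C#CC[C@]23C=CC(=O)C[C@H]2C(C(=O)SCC)(CCC[C@@](C)(C(=O)OC(C)(C)C)/C=C/C(=O)OC(C)(C)C)C(=O)O3 | intermediate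
20 | ring-opened zwitterion: thioester enolate at C-10, allylpalladium at C-8 (σ-form drawn, ligands omitted, Pd on the face opposite C-10; not isolated) | C#CCC1([Pd+])C=CC(=O)C[C@H]1C(CCC[C@@](C)(C(=O)OC(C)(C)C)/C=C/C(=O)OC(C)(C)C)=C([O-])SCC | intermediate
21 | ring A closed zwitterion: tert-butyl ester enolate at C-6, allylpalladium at C-8 (σ-form drawn, ligands omitted; not isolated) | C#CCC1([Pd+])C=CC(=O)C[C@H]1[C@]2(C(=O)SCC)CCC[C@@](C)(C(=O)OC(C)(C)C)[C@H]2C=C([O-])OC(C)(C)C | intermediate
22 | tricyclic enone thioester (rings A, B, C; C-13=C-14 enone, C-12 ketone; 4R; H-5β, H-9β, 6β-CO2tBu, 8β-propargyl, C-20 α as S-ethyl thioester) | C#CC[C@]23C=CC(=O)C[C@H]2[C@]1(C(=O)SCC)CCC[C@@](C)(C(=O)OC(C)(C)C)[C@H]1[C@@H]3C(=O)OC(C)(C)C | intermediate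
23 | dimethylphenylsilyl enol ether of the 13,14-dihydro ketone (C-12=C-13) | C#CC[C@]23CC=C(O[Si](C)(C)c4ccccc4)C[C@H]2[C@]1(C(=O)SCC)CCC[C@@](C)(C(=O)OC(C)(C)C)[C@H]1[C@@H]3C(=O)OC(C)(C)C | intermediate
24 | tetracyclic 12-oxo-16-ene, C-20 S-ethyl thioester, 7,19-di-tert-butyl ester | C=C1C[C@]23C[C@H]1C(=O)C[C@H]2[C@]1(C(=O)SCC)CCC[C@@](C)(C(=O)OC(C)(C)C)[C@H]1[C@@H]3C(=O)OC(C)(C)C | intermediate
25 | target 7,19-di-tert-butyl ester (C-20 aldehyde) | C=C1C[C@]23C[C@H]1C(=O)C[C@H]2[C@]1(C=O)CCC[C@@](C)(C(=O)OC(C)(C)C)[C@H]1[C@@H]3C(=O)OC(C)(C)C | intermediate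
26 | CNP0412196.1 (gibberellane-type 20-al, 12-oxo, 16-ene, 7,19-dioic acid) | C=C1C[C@]23C[C@H]1C(=O)C[C@H]2[C@]1(C=O)CCC[C@@](C)(C(=O)O)[C@H]1[C@@H]3C(=O)O | target

**Totals**
Total steps: 16. Longest linear sequence: 15 (steps 1–7 and 9–16, from compound 1).

**Steps most likely to fail**

1. Step 12. Process at risk: the allylpalladium zwitterion may lose the C-9 hydrogen and aromatise ring C to a phenol, or the C-10 enolate may close directly onto the allyl unit, faster than the hindered Michael addition to C-5 takes place. Fallback (known chemistry, the Michael addition is run under base before any allyl cation exists): it sets out from 19. AgOCOCF3 in aqueous THF hydrolyses the thioester, and warming in toluene decarboxylates the malonic acid to the monosubstituted lactone F1, whose lactone carbonyl is now C-20. TMSOTf-catalysed ketalisation with 1,2-bis(trimethylsilyloxy)ethane at −78 °C protects the C-12 ketone as the dioxolane F2. LiN(SiMe3)2 (2.2 equiv, one equivalent being allowed for the alkyne C–H; THF, −78 to 0 °C) forms the lactone enolate, which adds 6-exo to the enoate from the convex face of the bicyclic lactone. Pd(PPh3)4 (5 mol %) then lets the lithium ester enolate displace the allylic lactone carboxylate at C-8 (intramolecular Tsuji–Trost alkylation) to give, after work-up with dilute HCl at 0 °C, the C-20 carboxylic acid F3. Dilute HCl in THF at 25 °C removes the ketal to give the keto acid F4, and EtSH/DCC/DMAP converts F4 into the thioester, which comes back to the route at 22.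

2. Step 11. Process at risk: poor discrimination between the two enone arms, or a base-catalysed background cyclisation, giving the wrong ring C configuration relative to C-4. Fallback (diastereomer separation in place of catalyst control): it sets out from 18. Achiral DBU in CH2Cl2 closes both cis-lactones, 19 and its ring diastereomer F5 (3aR,7aR), which differ as diastereomers because of the remote C-4 centre and are separated by chromatography. F5 is recycled by DBU-induced retro-Michael/Michael equilibration. The fallback comes back to the route at 19.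

3. Step 13. Process at risk: the copper hydride may be consumed by the terminal alkyne (acetylide formation or hydrocupration) or deliver hydride in the 1,2 sense. Fallback (regiocontrol by kinetic deprotonation in place of reductive enolate formation): it sets out from 22. Iminium-catalysed transfer hydrogenation (Hantzsch ester, dibenzylammonium trifluoroacetate, THF) gives the saturated ketone F6. LiN(SiMe3)2 (1.05 equiv) with Me3SiCl at −78 °C deprotonates the less hindered C-13 (C-11 is shielded by C-9 and the quaternary C-10) to give the trimethylsilyl enol ether F7. F7 is cyclised under the conditions of step 14 and comes back to the route at 24.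

**Further compounds**
F1 | step 12 | (3aS,7aS)-lactone without the thioester (C-10 carries H; C-3 epimers) | C#CC[C@]23C=CC(=O)C[C@H]2C(CCC[C@@](C)(C(=O)OC(C)(C)C)/C=C/C(=O)OC(C)(C)C)C(=O)O3
F2 | step 12 | ethylene ketal of F1 at C-12 | C#CC[C@]23C=CC4(OCCO4)C[C@H]2C(CCC[C@@](C)(C(=O)OC(C)(C)C)/C=C/C(=O)OC(C)(C)C)C(=O)O3
F3 | step 12 | tricyclic C-20 carboxylic acid, C-12 ethylene ketal | C#CC[C@]23C=CC4(OCCO4)C[C@H]2[C@]1(C(=O)O)CCC[C@@](C)(C(=O)OC(C)(C)C)[C@H]1[C@@H]3C(=O)OC(C)(C)C
F4 | step 12 | tricyclic enone C-20 carboxylic acid | C#CC[C@]23C=CC(=O)C[C@H]2[C@]1(C(=O)O)CCC[C@@](C)(C(=O)OC(C)(C)C)[C@H]1[C@@H]3C(=O)OC(C)(C)C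
F5 | step 11 | (3aR,7aR) ring diastereomer of 19 | C#CC[C@@]23C=CC(=O)C[C@@H]2C(C(=O)SCC)(CCC[C@@](C)(C(=O)OC(C)(C)C)/C=C/C(=O)OC(C)(C)C)C(=O)O3
F6 | step 13 | 13,14-dihydro ketone of 22 | C#CC[C@]23CCC(=O)C[C@H]2[C@]1(C(=O)SCC)CCC[C@@](C)(C(=O)OC(C)(C)C)[C@H]1[C@@H]3C(=O)OC(C)(C)C
F7 | step 13 | trimethylsilyl enol ether of F6 (C-12=C-13) | C#CC[C@]23CC=C(O[Si](C)(C)C)C[C@H]2[C@]1(C(=O)SCC)CCC[C@@](C)(C(=O)OC(C)(C)C)[C@H]1[C@@H]3C(=O)OC(C)(C)C
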